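## Retrosynthetic overview

1. Target 10 ⇒ 5-deoxyflavonol 7: the C5–O bond is made last, by carbonyl-directed peri C–H borylation/oxidation (the new step).
2. 7 ⇒ chalcone 6: one oxidative cyclisation closes the pyranone ring (O1–C2) and forms the C3–O bond. This is the only ring formed; rings A and B are bought.
3. 6 ⇒ acetophenone 4 + vanillin 5 (aldol condensation).
4. 4 ⇒ gallacetophenone 1 by two chemoselective O-alkylations (4-O-prenyl with 2, then 3-O-methyl).

Assumption: the target SMILES has no stereocentre and no stereogenic double bond (the prenyl alkene carries two identical methyls), so the compound is achiral and no stereocontrol is needed.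

## Route

Step 1
Reactants: 1 1-(2,3,4-trihydroxyphenyl)ethanone (gallacetophenone); 2 1-bromo-3-methylbut-2-ene (prenyl bromide)
Product: 3 1-[2,3-dihydroxy-4-(3-methylbut-2-en-1-yloxy)phenyl]ethanone
Conditions: 2 (1.05 equiv), NaHCO3 (1.5 equiv), DMF, N2, 40 °C
Reagents that add atoms: none
Why: Williamson etherification; NaHCO3 ionises only the most acidic 4-OH (para to the acetyl group, whereas the 2-OH is held in the C=O hydrogen bond and the 3-OH is the weakest acid), so SN2 attack on the allylic bromide gives the 4-O-prenyl ether.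

Step 2
Reactants: 3 1-[2,3-dihydroxy-4-(3-methylbut-2-en-1-yloxy)phenyl]ethanone
Product: 4 1-[2-hydroxy-3-methoxy-4-(3-methylbut-2-en-1-yloxy)phenyl]ethanone
Conditions: MeI (1.1 equiv), K2CO3 (1.1 equiv), acetone, 40 °C
Reagents that add atoms: iodomethane, CI
Why: Williamson etherification; the chelated 2-OH is far less nucleophilic than the free 3-OH, so one equivalent of MeI methylates O-3 only.

Step 3
Reactants: 4 1-[2-hydroxy-3-methoxy-4-(3-methylbut-2-en-1-yloxy)phenyl]ethanone; 5 4-hydroxy-3-methoxybenzaldehyde (vanillin)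
Product: 7 3-hydroxy-2-(4-hydroxy-3-methoxyphenyl)-8-methoxy-7-[(3-methylbut-2-en-1-yl)oxy]-4H-chromen-4-one, via chalcone 6 (not isolated)
Conditions: 50% aq. KOH (10 equiv), EtOH, rt→45 °C, 36 h; then MeOH, 30% H2O2 (4 equiv), 0 °C→rt; AcOH to pH 4
Reagents that add atoms: hydrogen peroxide, OO
Why: Claisen–Schmidt condensation gives the E-chalcone, and alkaline peroxide then effects the Algar–Flynn–Oyamada oxidative cyclisation (O1–C2 and C3–O bonds); with no 6'-substituent the flavonol, not the aurone, is expected, the prenyl alkene is inert to HOO⁻, and no stereocentre is formed.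

Step 4
Reactants: 7 3-hydroxy-2-(4-hydroxy-3-methoxyphenyl)-8-methoxy-7-[(3-methylbut-2-en-1-yl)oxy]-4H-chromen-4-one
Product: 10 3,5-dihydroxy-2-(4-hydroxy-3-methoxyphenyl)-8-methoxy-7-[(3-methylbut-2-en-1-yl)oxy]-4H-chromen-4-one, via bis-O-boryl flavonol 8 (not isolated), via C5-boronate 9 (not isolated)
Conditions: HBpin (2.2 equiv), 2-MeTHF, rt, 1 h; then B2pin2 (1.2 equiv), [Ir(OMe)(cod)]2 (2.5 mol %), P[3,5-(CF3)2C6H3]3 (10 mol %), 80 °C; then 30% H2O2, aq. NaOH, 0 °C; aq. NH4Cl
Reagents that add atoms: pinacolborane, CC1(C)OBOC1(C)C, and bis(pinacolato)diboron, CC1(C)OB(OC1(C)C)B1OC(C)(C)C(C)(C)O1 (boryl groups of 8 and 9 only); hydrogen peroxide, OO (the C5 oxygen of 10)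
Why: Proposed new method: HBpin first converts both OH groups into non-acidic, non-chelating O–Bpin esters (8); an Ir(III) tris(boryl) complex with one electron-poor monophosphine has two free cis sites, so it can bind the C4 carbonyl lone pair on the C5 side and cleave the only C–H bond within reach (C5–H, five-membered iridacycle) to give 9; cold alkaline H2O2 then turns C5–B into the C5–O bond and hydrolyses the O–B esters, conditions the flavonol and prenyl ether already survived in step 3; the closest known reaction type is Ir-catalysed carbonyl-directed ortho-C–H borylation of aryl ketones and benzoates with monodentate P/As ligands followed by oxidation, together with in-flask O–Bpin masking of phenols, neither shown at the peri C5–H of a chromone or on a free flavonol.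

## Compound list

1 | 1-(2,3,4-trihydroxyphenyl)ethanone (gallacetophenone) | CC(=O)c1ccc(O)c(O)c1O | starting material
2 | 1-bromo-3-methylbut-2-ene (prenyl bromide) | CC(C)=CCBr | starting material
3 | 1-[2,3-dihydroxy-4-(3-methylbut-2-en-1-yloxy)phenyl]ethanone | CC(=O)c1ccc(OCC=C(C)C)c(O)c1O | intermediate
4 | 1-[2-hydroxy-3-methoxy-4-(3-methylbut-2-en-1-yloxy)phenyl]ethanone | CC(=O)c1ccc(OCC=C(C)C)c(OC)c1O | intermediate
5 | 4-hydroxy-3-methoxybenzaldehyde (vanillin) | COc1cc(C=O)ccc1O | starting material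
6 | (E)-1-[2-hydroxy-3-methoxy-4-(3-methylbut-2-en-1-yloxy)phenyl]-3-(4-hydroxy-3-methoxyphenyl)prop-2-en-1-one (chalcone) | COc1cc(/C=C/C(=O)c2ccc(OCC=C(C)C)c(OC)c2O)ccc1O | intermediate (not isolated)
7 | 3-hydroxy-2-(4-hydroxy-3-methoxyphenyl)-8-methoxy-7-[(3-methylbut-2-en-1-yl)oxy]-4H-chromen-4-one | COc1cc(-c2oc3c(OC)c(OCC=C(C)C)ccc3c(=O)c2O)ccc1O | intermediate
8 | 7 with O-3 and O-4' both converted into pinacolboryl (O–Bpin) esters | COc1cc(-c2oc3c(OC)c(OCC=C(C)C)ccc3c(=O)c2OB2OC(C)(C)C(C)(C)O2)ccc1OB1OC(C)(C)C(C)(C)O1 | intermediate (not isolated)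
9 | 8 carrying an additional Bpin group on C5 | COc1cc(-c2oc3c(OC)c(OCC=C(C)C)cc(B4OC(C)(C)C(C)(C)O4)c3c(=O)c2OB2OC(C)(C)C(C)(C)O2)ccc1OB1OC(C)(C)C(C)(C)O1 | intermediate (not isolated)
10 | 3,5-dihydroxy-2-(4-hydroxy-3-methoxyphenyl)-8-methoxy-7-[(3-methylbut-2-en-1-yl)oxy]-4H-chromen-4-one | COc1cc(-c2oc3c(OC)c(OCC=C(C)C)cc(O)c3c(=O)c2O)ccc1O | target

## Step count and risks

Total step count: 4. Longest linear sequence: 4 steps (1 → 3 → 4 → 7 → 10).

**Step 4 (proposed new step, highest risk).** It could fail through sterically controlled borylation on ring B or at C6, through Ir–H isomerisation or cleavage of the prenyl ether, or because the 3-O–B group ties up the carbonyl. The fallback uses known chemistry, sets out from 7 and comes back at 10.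
- The prenyl ether of 7 is cleaved (cat. Yb(OTf)3, MeNO2, rt) to give 3,7-dihydroxy-2-(4-hydroxy-3-methoxyphenyl)-8-methoxy-4H-chromen-4-one F1.
- F1 is subjected to the known Ru(II)-catalysed carbonyl-directed C5–H hydroxylation of flavones ([RuCl2(p-cymene)]2, PhI(OCOCF3)2, TFA/TFAA, 80 °C). TFAA masks every hydroxyl in the flask, so the product forms as limocitrin tetrakis(trifluoroacetate) F2.
- Work-up with aq. NaHCO3/MeOH hydrolyses F2 to 3,5,7-trihydroxy-2-(4-hydroxy-3-methoxyphenyl)-8-methoxy-4H-chromen-4-one (limocitrin) F3.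
- Ac2O/pyridine/DMAP gives limocitrin tetraacetate F4.
- PhSH/imidazole in NMP removes only the most labile 7-acetate, giving 3,5,4'-tri-O-acetyl-limocitrin F5.
- The single free 7-OH is alkylated with prenyl bromide 2 (K2CO3, acetone, rt) to give 3,5,4'-tri-O-acetyl-7-O-prenyl-limocitrin F6.
- K2CO3/MeOH at rt removes the three acetates and delivers 10.

**Step 3 (one-pot condensation/oxidative cyclisation with unprotected vanillin).** The vanillin phenoxide slows the aldol, and leftover aldehyde consumes peroxide by Dakin oxidation. The fallback is a protected, stepwise sequence that sets out from 4 and 5 and comes back at 7.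
- Vanillin 5 is protected (MOMCl, iPr2NEt, CH2Cl2) as 3-methoxy-4-(methoxymethoxy)benzaldehyde F7.
- Condensation of F7 with 4 (KOH, EtOH, rt) gives the isolated (E)-1-[2-hydroxy-3-methoxy-4-(3-methylbut-2-en-1-yloxy)phenyl]-3-[3-methoxy-4-(methoxymethoxy)phenyl]prop-2-en-1-one F8.
- Algar–Flynn–Oyamada oxidation of purified F8 (H2O2, NaOH, MeOH, 0 °C) gives 3-hydroxy-8-methoxy-2-[3-methoxy-4-(methoxymethoxy)phenyl]-7-[(3-methylbut-2-en-1-yl)oxy]-4H-chromen-4-one F9.
- Mild methanolysis (2 M HCl/MeOH, rt) removes the MOM group and returns 7.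

**Step 1 (mono-O-prenylation of a triol).** Bis-alkylation, C-prenylation and catechol oxidation are possible. The fallback installs prenyl last, on a substrate with only one reactive hydroxyl; it sets out from 1 and comes back at 4, bypassing 3.
- 1 is benzylated at O-4 (BnBr, NaHCO3, cat. NaI, MeCN, reflux) to give 1-[4-(benzyloxy)-2,3-dihydroxyphenyl]ethanone F10.
- MeI/K2CO3/acetone methylates the free 3-OH to give 1-[4-(benzyloxy)-2-hydroxy-3-methoxyphenyl]ethanone F11.
- Hydrogenolysis (H2, Pd/C, EtOAc) gives 1-(2,4-dihydroxy-3-methoxyphenyl)ethanone F12.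
- Prenyl bromide 2 (K2CO3, acetone, reflux) alkylates only the non-chelated 4-OH of F12 and gives 4.

Further compounds

F1 | step 4 | 3,7-dihydroxy-2-(4-hydroxy-3-methoxyphenyl)-8-methoxy-4H-chromen-4-one | COc1cc(-c2oc3c(OC)c(O)ccc3c(=O)c2O)ccc1O
F2 | step 4 | limocitrin tetrakis(trifluoroacetate) | COc1cc(-c2oc3c(OC)c(OC(=O)C(F)(F)F)cc(OC(=O)C(F)(F)F)c3c(=O)c2OC(=O)C(F)(F)F)ccc1OC(=O)C(F)(F)F
F3 | step 4 | 3,5,7-trihydroxy-2-(4-hydroxy-3-methoxyphenyl)-8-methoxy-4H-chromen-4-one (limocitrin) | COc1cc(-c2oc3c(OC)c(O)cc(O)c3c(=O)c2O)ccc1O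
F4 | step 4 | limocitrin tetraacetate | COc1cc(-c2oc3c(OC)c(OC(C)=O)cc(OC(C)=O)c3c(=O)c2OC(C)=O)ccc1OC(C)=O
F5 | step 4 | 3,5,4'-tri-O-acetyl-limocitrin (7-OH free) | COc1cc(-c2oc3c(OC)c(O)cc(OC(C)=O)c3c(=O)c2OC(C)=O)ccc1OC(C)=O
F6 | step 4 | 3,5,4'-tri-O-acetyl-7-O-prenyl-limocitrin | COc1cc(-c2oc3c(OC)c(OCC=C(C)C)cc(OC(C)=O)c3c(=O)c2OC(C)=O)ccc1OC(C)=O
F7 | step 3 | 3-methoxy-4-(methoxymethoxy)benzaldehyde | COCOc1ccc(C=O)cc1OC
F8 | step 3 | (E)-1-[2-hydroxy-3-methoxy-4-(3-methylbut-2-en-1-yloxy)phenyl]-3-[3-methoxy-4-(methoxymethoxy)phenyl]prop-2-en-1-one | COCOc1ccc(/C=C/C(=O)c2ccc(OCC=C(C)C)c(OC)c2O)cc1OC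
F9 | step 3 | 3-hydroxy-8-methoxy-2-[3-methoxy-4-(methoxymethoxy)phenyl]-7-[(3-methylbut-2-en-1-yl)oxy]-4H-chromen-4-one | COCOc1ccc(-c2oc3c(OC)c(OCC=C(C)C)ccc3c(=O)c2O)cc1OC
F10 | step 1 | 1-[4-(benzyloxy)-2,3-dihydroxyphenyl]ethanone | CC(=O)c1ccc(OCc2ccccc2)c(O)c1O
F11 | step 1 | 1-[4-(benzyloxy)-2-hydroxy-3-methoxyphenyl]ethanone | CC(=O)c1ccc(OCc2ccccc2)c(OC)c1O
F12 | step 1 | 1-(2,4-dihydroxy-3-methoxyphenyl)ethanone | CC(=O)c1ccc(O)c(OC)c1O
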